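**Plan** (prostanoid numbering: ester carbon C1, ring C8–C12, lower chain C13–C20)
- Cuts, in retrosynthetic order: the C12 acetate; the C5=C6/C7=C8 dienone, traced back to a C8 alkynyl ketone (C6≡C7); the ring bond C8–C12; C7–C8 (acetylide plus aldehyde); C12–C13 (furyllithium plus allylic bromide).
- Enabling feature: the ring C8–C9(=O)–C10(Br)=C11–C12(O) is a 4-oxygenated cyclopent-2-enone. It is the rearrangement product of a 2-furylcarbinol in which furan C2, C3, C4 and C5 become C9, C10, C11 and C12 and the carbinol carbon becomes C8.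
- Forward: 3-bromofuran-2-carbaldehyde is alkylated at furan C5 (C12–C13) and the alkyne ester is added to the aldehyde (C7–C8). The furan is then rearranged into the only ring (C8–C12), the alkyne is isomerised to the 5E dienone, C12–OH is acetylated, and the C7=C8 geometry is sorted last.
- Stereochemistry: C12 comes from the chiral acid in the 4π closure, 14Z from (Z)-oct-2-en-1-ol, and 5E from thermodynamic control. 7Z comes from photoequilibration and separation.

Key step: step 6

Assumption: the (R)-configured acid is written as the antipode that delivers the required C12 configuration; precedent does not predict which antipode does so, and the (S)-acid would be used if the first experiment shows the opposite sense.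

Step 1
Reactants: 1 (2Z)-oct-2-en-1-ol
Product: 2 (2Z)-1-bromooct-2-ene
Conditions: CBr4, PPh3, CH2Cl2, 0 °C
Reagents that add atoms: carbon tetrabromide, BrC(Br)(Br)Br
Why: Appel bromination of a primary allylic alcohol proceeds by SN2 displacement of the oxyphosphonium at 0 °C, so the Z double bond should be kept and no allylic transposition is expected.

Step 2
Reactants: 3 3-bromofuran-2-carbaldehyde
Product: 4 2-(3-bromofuran-2-yl)-1,3-dioxolane
Conditions: HOCH2CH2OH, p-TsOH·H2O (cat.), benzene, reflux, Dean–Stark trap
Reagents that add atoms: ethylene glycol, OCCO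
Why: Acid-catalysed acetalisation with azeotropic removal of water masks the aldehyde as a dioxolane that tolerates the amide base of step 3.

Step 3
Reactants: 4 2-(3-bromofuran-2-yl)-1,3-dioxolane; 2 (2Z)-1-bromooct-2-ene
Product: 6 2-[3-bromo-5-[(2Z)-oct-2-en-1-yl]furan-2-yl]-1,3-dioxolane, via furyllithium 5 (not isolated)
Conditions: LiN(i-Pr)2 (LDA), THF, −78 °C; then 2, −78 → 0 °C; aq. NH4Cl
Reagents that add atoms: none
Why: With C2 blocked, the amide base removes the only remaining α-proton of the furan (C5) by deprotonation without bromine–lithium exchange, and the furyllithium alkylates the primary allylic bromide by SN2 at low temperature, which forms C12–C13 and keeps the Z alkene.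

Step 4
Reactants: 6 2-[3-bromo-5-[(2Z)-oct-2-en-1-yl]furan-2-yl]-1,3-dioxolane
Product: 7 3-bromo-5-[(2Z)-oct-2-en-1-yl]furan-2-carbaldehyde
Conditions: 1 M HCl (cat.), THF/H2O, 23 °C
Reagents that add atoms: water, O
Why: Acetal hydrolysis under mild aqueous acid frees the aldehyde while the furan and the skipped Z alkene should be left alone.

Step 5
Reactants: 7 3-bromo-5-[(2Z)-oct-2-en-1-yl]furan-2-carbaldehyde; 8 methyl hept-6-ynoate
Product: 10 methyl 8-[3-bromo-5-[(2Z)-oct-2-en-1-yl]furan-2-yl]-8-hydroxyoct-6-ynoate (racemic), via zinc acetylide 9 (not isolated)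
Conditions: Me2Zn (2 equiv), 8 (2 equiv), toluene, 23 °C; then 7, 0 → 23 °C; aq. NH4Cl
Reagents that add atoms: none
Why: Me2Zn deprotonates the terminal alkyne to a zinc acetylide that tolerates the methyl ester and adds to the non-enolisable aldehyde (alkynylzinc 1,2-addition), forming C7–C8; the carbinol is racemic, which is immaterial because C8 is ionised in step 6.

Step 6
Reactants: 10 methyl 8-[3-bromo-5-[(2Z)-oct-2-en-1-yl]furan-2-yl]-8-hydroxyoct-6-ynoate
Product: 13 methyl 7-[(1S,5S)-3-bromo-5-hydroxy-5-[(2Z)-oct-2-en-1-yl]-2-oxocyclopent-3-en-1-yl]hept-6-ynoate, via hemiketal 11 (not isolated), via ring-opened enol ketone 12 (not isolated)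
Conditions: (R)-N-triflylphosphoramide of 3,3'-bis(2,4,6-triisopropylphenyl)-1,1'-bi-2-naphthol (10 mol %), H2O (5 equiv), PhCF3, 40 °C
Reagents that add atoms: water, O
Why: Proposed new method: the chiral acid should ionise the propargylic furylcarbinol to a furfuryl cation whose charge rests mainly on the oxocarbenium carbon C12, water adds there to give hemiketal 11, ring opening gives enol ketone 12, and its O-protonated form, a dihydroxypentadienyl cation held as an ion pair by the phosphoramide anion, closes between C8 and C12 and then loses a proton to give the enone; the closest known reaction types are the racemic acid-catalysed Piancatelli rearrangement of 5-alkyl-2-furylcarbinols in water and the chiral phosphoric acid catalysed aza-Piancatelli rearrangement, so enantiocontrol with water as the nucleophile is the untested part. The five-membered carbocycle is closed by a thermal conrotatory 4π electrocyclisation of the pentadienyl cation (Nazarov-type closure). C12 is set by the sense of conrotation, which the hydrogen-bonded chiral counteranion has to impose (catalyst control), while C8 follows from the two termini turning with the hydroxyl and the alkynyl group on the outside, which places them trans (control by the electrocyclic geometry). The step needs water to attack C12 and not the alkyne terminus C6 (Meyer–Schuster path); the ring oxygen, which concentrates the charge on C12, and the small amount of water in a non-polar solvent should secure this. C8 is erased again in step 7, so only the facial selectivity at C12 counts for the target.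

Step 7
Reactants: 13 methyl 7-[(1S,5S)-3-bromo-5-hydroxy-5-[(2Z)-oct-2-en-1-yl]-2-oxocyclopent-3-en-1-yl]hept-6-ynoate
Product: 15 methyl (5E)-7-[(2R)-4-bromo-2-hydroxy-2-[(2Z)-oct-2-en-1-yl]-5-oxocyclopent-3-en-1-ylidene]hept-5-enoate as the 7E/7Z mixture, via allenone 14 (not isolated)
Conditions: Et3N (0.5 equiv), toluene, 23 °C; then PPh3 (20 mol %), 23 → 60 °C; exclusion of light
Reagents that add atoms: none
Why: Et3N shifts the acidic C8 proton to C6 (propargyl-to-allenyl ketone isomerisation), then PPh3 adds to the central allene carbon C7 and is expelled again after proton shifts from C5 (phosphine-catalysed allenone-to-dienone isomerisation), which should give the thermodynamically preferred 5E geometry and removes the C8 stereocentre; the C12 hydroxyl is kept free here because it is a poor leaving group for the enolate intermediates, whereas an acetate could be eliminated.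

Step 8
Reactants: 15 methyl (5E)-7-[(2R)-4-bromo-2-hydroxy-2-[(2Z)-oct-2-en-1-yl]-5-oxocyclopent-3-en-1-ylidene]hept-5-enoate (7E/7Z mixture)
Product: 16 methyl (5E)-7-[(2R)-2-acetoxy-4-bromo-2-[(2Z)-oct-2-en-1-yl]-5-oxocyclopent-3-en-1-ylidene]hept-5-enoate as the 7E/7Z mixture
Conditions: Ac2O, DMAP, Et3N, CH2Cl2, 23 → 40 °C; exclusion of light
Reagents that add atoms: acetic anhydride, CC(=O)OC(C)=O
Why: DMAP-catalysed acyl transfer esterifies the tertiary C12 alcohol, and because C8 no longer carries a proton the new acetate cannot be lost by E1cB elimination; the configuration at C12 is not touched.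

Step 9
Reactants: 16 methyl (5E)-7-[(2R)-2-acetoxy-4-bromo-2-[(2Z)-oct-2-en-1-yl]-5-oxocyclopent-3-en-1-ylidene]hept-5-enoate (7E/7Z mixture)
Product: 17 methyl (5E,7Z)-7-[(2R)-2-acetoxy-4-bromo-2-[(2Z)-oct-2-en-1-yl]-5-oxocyclopent-3-en-1-ylidene]hept-5-enoate (target)
Conditions: preparative HPLC (SiO2, hexane/EtOAc) to collect the 7Z isomer; 7E fraction: hν (350 nm, borosilicate filter), benzene, 23 °C, to the photostationary mixture; separation and irradiation repeated
Reagents that add atoms: none
Why: E/Z photoisomerisation of the dienone lets the exocyclic C7=C8 bond rotate in the excited state, the photostationary mixture should hold a useful share of the 7Z isomer, which should be separable from the 7E isomer, and recycling converts the remainder; C12 and the 14Z alkene lie outside the chromophore and should be unaffected.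

**Compound list**
1 | (2Z)-oct-2-en-1-ol | CCCCC/C=C\CO | starting material
2 | (2Z)-1-bromooct-2-ene | CCCCC/C=C\CBr | intermediate
3 | 3-bromofuran-2-carbaldehyde | O=Cc1occc1Br | starting material
4 | 2-(3-bromofuran-2-yl)-1,3-dioxolane | Brc1ccoc1C1OCCO1 | intermediate
5 | [4-bromo-5-(1,3-dioxolan-2-yl)furan-2-yl]lithium (formed in the flask) | [Li]c1cc(Br)c(o1)C1OCCO1 | intermediate
6 | 2-[3-bromo-5-[(2Z)-oct-2-en-1-yl]furan-2-yl]-1,3-dioxolane | CCCCC/C=C\Cc1cc(Br)c(o1)C1OCCO1 | intermediate
7 | 3-bromo-5-[(2Z)-oct-2-en-1-yl]furan-2-carbaldehyde | CCCCC/C=C\Cc1cc(Br)c(C=O)o1 | intermediate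
8 | methyl hept-6-ynoate | C#CCCCCC(=O)OC | starting material
9 | methyl 7-(methylzincio)hept-6-ynoate (formed in the flask) | C[Zn]C#CCCCCC(=O)OC | intermediate
10 | methyl 8-[3-bromo-5-[(2Z)-oct-2-en-1-yl]furan-2-yl]-8-hydroxyoct-6-ynoate (racemic at C8) | CCCCC/C=C\Cc1cc(Br)c(o1)C(O)C#CCCCCC(=O)OC | intermediate
11 | methyl 8-[3-bromo-5-hydroxy-5-[(2Z)-oct-2-en-1-yl]furan-2(5H)-ylidene]oct-6-ynoate (hemiketal, formed in the flask, C12 and the exocyclic alkene not defined) | CCCCC/C=C\CC1(O)C=C(Br)C(=CC#CCCCCC(=O)OC)O1 | intermediate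
12 | methyl (10E,14Z)-10-bromo-9-hydroxy-12-oxoicosa-8,10,14-trien-6-ynoate (ring-opened enol ketone, formed in the flask, C8=C9 geometry not defined) | CCCCC/C=C\CC(=O)/C=C(Br)\C(O)=CC#CCCCCC(=O)OC | intermediate
13 | methyl 7-[(1S,5S)-3-bromo-5-hydroxy-5-[(2Z)-oct-2-en-1-yl]-2-oxocyclopent-3-en-1-yl]hept-6-ynoate (alkynyl chain trans to the hydroxyl) | CCCCC/C=C\C[C@@]1(O)C=C(Br)C(=O)[C@H]1C#CCCCCC(=O)OC | intermediate
14 | methyl 7-[(2R)-4-bromo-2-hydroxy-2-[(2Z)-oct-2-en-1-yl]-5-oxocyclopent-3-en-1-ylidene]hept-6-enoate (allenone, formed in the flask, allene axis not defined) | CCCCC/C=C\C[C@@]1(O)C=C(Br)C(=O)C1=C=CCCCCC(=O)OC | intermediate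
15 | methyl (5E)-7-[(2R)-4-bromo-2-hydroxy-2-[(2Z)-oct-2-en-1-yl]-5-oxocyclopent-3-en-1-ylidene]hept-5-enoate (7E/7Z mixture) | CCCCC/C=C\C[C@@]1(O)C=C(Br)C(=O)C1=C/C=C/CCCC(=O)OC | intermediate
16 | methyl (5E)-7-[(2R)-2-acetoxy-4-bromo-2-[(2Z)-oct-2-en-1-yl]-5-oxocyclopent-3-en-1-ylidene]hept-5-enoate (7E/7Z mixture) | CCCCC/C=C\C[C@@]1(OC(C)=O)C=C(Br)C(=O)C1=C/C=C/CCCC(=O)OC | intermediate
17 | methyl (5E,7Z)-7-[(2R)-2-acetoxy-4-bromo-2-[(2Z)-oct-2-en-1-yl]-5-oxocyclopent-3-en-1-ylidene]hept-5-enoate (5E,7Z,14Z,12R in prostanoid numbering) | CCCCC/C=C\C[C@@]1(OC(C)=O)C=C(Br)C(=O)/C1=C\C=C\CCCC(=O)OC | target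

**Step count**
Total steps: 9. Longest linear sequence: 8 steps (steps 2 to 9, from 3); step 1 is a one-step side branch.

**Steps most likely to fail**

Step 6. The ion pair may give too little facial bias in the conrotatory closure, or the cation may be diverted by water attack at C6 or by proton loss from C13. The fallback uses known chemistry and sets out from 10. The rearrangement is run without chiral control with Dy(OTf)3 (10 mol %) in t-BuOH/H2O at 80 °C, a racemic Piancatelli rearrangement. It should give the trans hydroxy ketone as the racemate, that is 13 together with its mirror image methyl 7-[(1R,5R)-3-bromo-5-hydroxy-5-[(2Z)-oct-2-en-1-yl]-2-oxocyclopent-3-en-1-yl]hept-6-ynoate F1. The two are separated by preparative HPLC on a chiral stationary phase (cellulose tris(3,5-dimethylphenylcarbamate) on silica), and 13 comes back to the route at step 7.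

Step 7. The phosphine may add to the bromo enone at C11, or the allenone may dimerise or cyclise (attack of the ketone oxygen or the C12 hydroxyl at C6) faster than the proton shifts occur. The fallback replaces the redox-neutral isomerisation by reduction followed by dehydrogenation and sets out from 13.
- Semihydrogenation (H2, Pd/CaCO3 poisoned with Pb(OAc)2, quinoline, EtOAc) should give the cis-alkenyl ketone methyl (6Z)-7-[(1S,5S)-3-bromo-5-hydroxy-5-[(2Z)-oct-2-en-1-yl]-2-oxocyclopent-3-en-1-yl]hept-6-enoate F2.
- TMSOTf and Et3N (CH2Cl2, 0 °C) silylate the C12 hydroxyl and turn the β,γ-unsaturated ketone into the silyl dienol ether methyl (6Z)-7-[(5R)-3-bromo-5-[(2Z)-oct-2-en-1-yl]-2,5-bis(trimethylsilyloxy)cyclopenta-1,3-dien-1-yl]hept-6-enoate F3.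
- DDQ (2,6-lutidine, CH2Cl2, 0 °C) removes hydride from C5 (quinone dehydrogenation of a dienol ether) and, after loss of the enol silyl group, should give the C12 silyl ether methyl (5E)-7-[(2R)-4-bromo-2-[(2Z)-oct-2-en-1-yl]-5-oxo-2-(trimethylsilyloxy)cyclopent-3-en-1-ylidene]hept-5-enoate F4.
- AcOH/THF/H2O frees the hydroxyl and returns 15.

Step 9. The photostationary mixture may be poor in the 7Z isomer, and irradiation may also turn the C5=C6 bond or degrade the cross-conjugated dienone acetate. The fallback sorts the geometry in the ground state at the alcohol stage and sets out from 15. HPLC separates the isomers of 15, and the 7E alcohol is re-equilibrated thermally with PPh3 (20 mol %, toluene, 60 °C), where reversible conjugate addition of the phosphine at C7 allows rotation about C7–C8 and leaves the isolated 14Z alkene alone. Separation and re-equilibration are repeated, and the pooled methyl (5E,7Z)-7-[(2R)-4-bromo-2-hydroxy-2-[(2Z)-oct-2-en-1-yl]-5-oxocyclopent-3-en-1-ylidene]hept-5-enoate F5 is acetylated under the conditions of step 8 in the dark to give 17.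

**Further compounds**
F1 | step 6 | methyl 7-[(1R,5R)-3-bromo-5-hydroxy-5-[(2Z)-oct-2-en-1-yl]-2-oxocyclopent-3-en-1-yl]hept-6-ynoate | CCCCC/C=C\C[C@]1(O)C=C(Br)C(=O)[C@@H]1C#CCCCCC(=O)OC
F2 | step 7 | methyl (6Z)-7-[(1S,5S)-3-bromo-5-hydroxy-5-[(2Z)-oct-2-en-1-yl]-2-oxocyclopent-3-en-1-yl]hept-6-enoate | CCCCC/C=C\C[C@@]1(O)C=C(Br)C(=O)[C@H]1/C=C\CCCCC(=O)OC
F3 | step 7 | methyl (6Z)-7-[(5R)-3-bromo-5-[(2Z)-oct-2-en-1-yl]-2,5-bis(trimethylsilyloxy)cyclopenta-1,3-dien-1-yl]hept-6-enoate | CCCCC/C=C\C[C@@]1(O[Si](C)(C)C)C=C(Br)C(O[Si](C)(C)C)=C1/C=C\CCCCC(=O)OC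
F4 | step 7 | methyl (5E)-7-[(2R)-4-bromo-2-[(2Z)-oct-2-en-1-yl]-5-oxo-2-(trimethylsilyloxy)cyclopent-3-en-1-ylidene]hept-5-enoate (7E/7Z mixture) | CCCCC/C=C\C[C@@]1(O[Si](C)(C)C)C=C(Br)C(=O)C1=C/C=C/CCCC(=O)OC
F5 | step 9 | methyl (5E,7Z)-7-[(2R)-4-bromo-2-hydroxy-2-[(2Z)-oct-2-en-1-yl]-5-oxocyclopent-3-en-1-ylidene]hept-5-enoate | CCCCC/C=C\C[C@@]1(O)C=C(Br)C(=O)/C1=C\C=C\CCCC(=O)OC
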